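2.00 h of reaction time is what separates Monday's from Thursday's in the recipes.

| flask | free monomer | pre-initiator | remark | time |
|---|---|---|---|---|
| north-west | 0.080 M | 0.57 mol% | run made earlier |  |
| north | 0.18 M | 0.57 mol% | run made earlier |  |
| south | 0.12 M | 0.85 mol% | run made earlier |  |
| Monday's | 0.12 M | 0.57 mol% |  | 6.0 h |
| Thursday's | 0.12 M | 0.57 mol% |  | 4.0 h |

| run | time / h | monomer in chains / % | free monomer / % |
|---|---|---|---|
| north-west | 0.500 | 0 | 99 |
| north-west | 1.33 | 1 | 97 |
| north-west | 2.50 | 2 | 98 |
| north-west | 4.00 | 9 | 92 |
| north-west | 6.00 | 18 | 82 |
| north-west | 8.00 | 32 | 65 |
| north | 0.500 | 0 | 100 |
| north | 1.00 | 0 | 99 |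
| north | 1.50 | 1 | 96 |
| north | 2.50 | 11 | 89 |
| north | 4.00 | 31 | 67 |
| north | 8.00 | 73 | 23 |
| south | 1.33 | 0 | 100 |
| south | 3.00 | 11 | 87 |
| south | 4.00 | 21 | 78 |
| south | 6.00 | 48 | 51 |
| south | 8.00 | 68 | 33 |

(scatter of a reading: 1.5 percentage points)

1. which of the two ends with the longer chains by the average number of monomer units in a chain (chains begun, living or dead) ("neither" if they lie within 10%) (Monday's / Thursday's / neither)
2. average number of monomer units in a chain (chains begun, living or dead) at the end, Monday's
3. average number of monomer units in a chain (chains begun, living or dead) at the end, Thursday's

- the average divides the monomer in chains by the number of chains begun, living and dead together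
- reactions considered so far: free monomer + initiator -> living end + monomer in chains; free monomer + living end -> monomer in chains + living end; pre-initiator -> initiator
- the earlier runs do not show the number of chains; that part of a forecast is a guess

**What is a chain length here?** It is monomer in chains divided by chains begun. No reaction considered ends a chain. So at a given level of free monomer each living end adds at the same hourly rate, and length is that rate times the age of the average chain.

**How old is the average chain?** In the north run, the square root of ln(charge/free monomer left) should rise linearly once chains begin. The readings at 2.50 h and 4.00 h put the start at a delay of 0.743 h, as a reading. I assume the same delay in Monday's and Thursday's, and that chains then begin steadily. Half of the remaining span gives Monday's 2.63 h of mean chain age, the hours since the average chain began. Thursday's has 1.63 h.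

**So which is longer?** Monday's chains are older than Thursday's, by a ratio of 1.61.

**But free monomer falls. Doesn't that hurt Monday's?** Yes, its late hours add less per end, so I expect a ratio somewhat below that. It should still clear the 10% margin.

**And the lengths themselves?** The hourly rate needs the number of chains, which the readings do not show. Any absolute length is a guess.

The forecast says Monday's, with 350 and 240. It adds: “Their ratio, about 1.45, is firmer than their absolute values”.

The flask gives Monday's, with 152 and 103.

    free monomer + initiator → living end + monomer in chains (k = 0.0230 /M/min)
    free monomer + living end → monomer in chains + living end, rate k2*[living end]*[free monomer] (k = 9.30 /M/min)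
    pre-initiator → initiator (k = 0.00770 /min)

The difference in time is the main reason the two lengths part: Thursday's goes from 103 to 152 when given Monday's time. Divided by mean chain age, Monday's length gives 57.8 /h, while the forecast's gives 133 /h. The growth constant times Monday's charge of free monomer gives 67.0 /h, a pseudo-first-order rate for each end. Monday's lies below this, with 65% of its free monomer left at the end. The neighbour of Monday's charged with 0.030 M of free monomer keeps 97% and reaches a length of 41.3. Taken at Monday's age, that is 15.7 /h, against 16.7 /h from the growth constant.

The earlier runs and the new flask were computed with constants of no real substance; the scatter is artificial.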